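A direct plan would join two differently protected orsellinic acid units to the B–C didepside phenol A1, esterify it to the 4-benzyloxy-6-methyl-2-pyrone-5-carboxylate A2 and build ring A on the pyrone by inverse-demand Diels–Alder addition of the tris(silyloxy)ethene A3 with loss of CO2 (tridepside A4); benzylation, desilylation, acetylation and hydrogenolysis would finish.
Its weakest steps would be the pyrone cycloaddition (an electron-rich 4-alkoxypyrone, crowded at C6: slow at 120 °C, regiochemistry unproven, two aryl esters exposed), the allyl, benzyl and silyl differentiation of orsellinic acid (seven steps, no added complexity) and the benzylation–desilylation–acetylation tail (three steps to place one acetate).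

The new route treats ring A as a folded tetraketide. Ring A (C1 to C6, oxygen on C2 and C4, acetoxy on C5, methyl on C6) is disconnected at its C1–C6 bond and at its ester bond to ring B O4. An acylketene released from acetoxy diketo-dioxinone 10 is captured by the O4 phenol of didepside 9, and the resulting 6-acetoxy-3,5,7-trioxooctanoate closes by aldol condensation. One operation thus makes the hindered depside bond and the pentasubstituted ring with the acetate already on O5, so no cycloaddition, no hydroxyl differentiation and no ether or silyl protection is needed. The same folding, with dioxinone 3, first grows ring B on benzyl orsellinate 5.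

Key step: step 6

Remark on the chemistry: the target is achiral, so no stereocentre has to be set, and the stereocentres of 8 and 10 to 13 are transient and left uncontrolled; chain positions C1 to C8 count from the ester (or ketene) carbon to the terminal methyl group; ring C is an unmodified orsellinic acid unit and is taken from the commercial acid.

Step 1
Reactants: 1 2,2,6-trimethyl-4H-1,3-dioxin-4-one
Product: 2 2,2-dimethyl-6-(2-oxopropyl)-4H-1,3-dioxin-4-one (keto-dioxinone)
Conditions: 1 (2 equiv), LiN(SiMe3)2 (2 equiv), THF, −78 °C; AcCl (1 equiv), −78 °C; aq. NH4Cl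
Reagents that add atoms: acetyl chloride, CC(=O)Cl
Why: Crossed Claisen-type γ-C-acylation of the lithium dienolate of the dioxinone, in which the second equivalent of dienolate deprotonates the more acidic product and so should prevent double acylation.

Step 2
Reactants: 2 2,2-dimethyl-6-(2-oxopropyl)-4H-1,3-dioxin-4-one
Product: 3 6-(2,4-dioxopentyl)-2,2-dimethyl-4H-1,3-dioxin-4-one (diketo-dioxinone)
Conditions: LiN(iPr)2 (2.2 equiv), THF, −78 °C; MeC(O)N(OMe)Me (1.1 equiv), −78 to −20 °C; 1 M HCl to pH 3
Reagents that add atoms: N-methoxy-N-methylacetamide, CC(=O)N(C)OC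
Why: Crossed Claisen condensation of the keto-dioxinone dianion, which reacts at its more basic terminal carbon with the Weinreb amide, whose lithium-chelated adduct should not release the acidic 1,3-diketone before work-up.

Step 3
Reactants: 4 orsellinic acid (2,4-dihydroxy-6-methylbenzoic acid)
Product: 5 benzyl 2,4-dihydroxy-6-methylbenzoate (benzyl orsellinate; ring C)
Conditions: BnBr (1.05 equiv), KHCO3 (1.1 equiv), DMF, rt
Reagents that add atoms: benzyl bromide, BrCc1ccccc1
Why: SN2 alkylation of the carboxylate, the only group that hydrogencarbonate deprotonates, so both phenols should stay free and the acid is never heated towards decarboxylation.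

Step 4
Reactants: 3 6-(2,4-dioxopentyl)-2,2-dimethyl-4H-1,3-dioxin-4-one; 5 benzyl 2,4-dihydroxy-6-methylbenzoate
Product: 9 benzyl 4-[(2,4-dihydroxy-6-methylbenzoyl)oxy]-2-hydroxy-6-methylbenzoate (benzyl lecanorate; rings B–C), via acylketene 6 (not isolated), via aryl triketo ester 7 (not isolated), via cyclic aldol 8 (not isolated)
Conditions: 3 (1.0 equiv), 5 (1.2 equiv), toluene, 110 °C; then Et3N (0.3 equiv), CH2Cl2, 0 °C to rt; aq. citric acid wash
Reagents that add atoms: none
Why: Retro-[4+2] loss of acetone from the dioxinone gives an acylketene that the unchelated O4 phenol of 5 traps, and the aryl 3,5,7-triketo ester closes by C2-to-C7 aldol condensation and enolisation (the dioxinone route to resorcylates), while O2–H is held in a hydrogen bond to the ester carbonyl and should not compete.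

Step 5
Reactants: 3 6-(2,4-dioxopentyl)-2,2-dimethyl-4H-1,3-dioxin-4-one
Product: 10 1-(2,2-dimethyl-4-oxo-4H-1,3-dioxin-6-yl)-2,4-dioxopentan-3-yl acetate (acetoxy diketo-dioxinone, racemic)
Conditions: Pb(OAc)4 (1.05 equiv), AcOH–CH2Cl2, 10 °C to rt
Reagents that add atoms: lead tetraacetate, CC(=O)O[Pb](OC(C)=O)(OC(C)=O)OC(C)=O
Why: α-Acetoxylation of a 1,3-diketone by tetravalent lead goes through the most enolised position, here the methylene between the two ketones and not the less acidic one next to the dioxinone, and the less enolised product should resist a second oxidation.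

Step 6
Reactants: 9 benzyl 4-[(2,4-dihydroxy-6-methylbenzoyl)oxy]-2-hydroxy-6-methylbenzoate; 10 1-(2,2-dimethyl-4-oxo-4H-1,3-dioxin-6-yl)-2,4-dioxopentan-3-yl acetate
Product: 14 benzyl 4-{[4-{[5-acetoxy-2,4-dihydroxy-6-methylbenzoyl]oxy}-2-hydroxy-6-methylbenzoyl]oxy}-2-hydroxy-6-methylbenzoate (benzyl ester of the target), via acetoxy acylketene 11 (not isolated), via acetoxy triketo aryl ester 12 (not isolated), via cyclic aldol 13 (not isolated)
Conditions: 9 (1.0 equiv, 0.3 M), 10 (1.5 equiv, added over 2 h), toluene, 110 °C; then Et3N (0.2 equiv), CH2Cl2, 0 °C; AcOH, aq. citric acid wash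
Reagents that add atoms: none
Why: Heating 10 expels acetone by retro-[4+2] fragmentation to acylketene 11, which the O4 phenol of ring B captures through a six-membered transition state that passes its proton to the acyl oxygen, so aryl ester 12 forms without activation of any 2,6-disubstituted benzoic acid. Catalytic amine then enolises the C2 methylene of 12, which adds to the C7 methyl ketone in a 6-(enolendo)-exo-trig aldol closure to carbinol 13, and loss of water with enolisation at C3 and C5 aromatises ring A, so that the ring C1–C6 bond is formed and the chain C6 acetoxy group ends on ring C5 next to the methyl group. The closest known reactions are the capture of dioxinone-derived acylketenes by alcohols and phenols and the aldol aromatisation of the resulting 3,5,7-triketo esters to 6-alkylresorcylates. The three stereocentres of 13 are uncontrolled and irrelevant, because all become sp2 carbons. The step needs capture at the free O4–H of ring B and not at the two O2–H groups, which are hydrogen-bonded to their ester carbonyls and poorer nucleophiles, and it needs capture to outrun lactonisation of 11 onto its own C5 enol, which slow addition of 10 to concentrated 9 should secure. The acetate should stay on O5 because that oxygen is never a free phenol, because the ring carbon that carries it has no β-hydrogen partner for its elimination, and because an O4 acetate would give up the conjugation of the O4 hydroxyl with the para ester carbonyl.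

Step 7
Reactants: 14 benzyl ester of the target
Product: 15 CNP0154030.0, 4-{[4-{[5-acetoxy-2,4-dihydroxy-6-methylbenzoyl]oxy}-2-hydroxy-6-methylbenzoyl]oxy}-2-hydroxy-6-methylbenzoic acid
Conditions: H2 (1 atm), 10% Pd/C, EtOAc, rt
Reagents that add atoms: none
Why: Hydrogenolysis of the single benzyl ester on palladium in a neutral aprotic medium leaves the aryl esters and the aryl acetate untouched, and no base or alcohol is present that could move the acetate to O4.

**Compound list**
1 | 2,2,6-trimethyl-4H-1,3-dioxin-4-one | CC1=CC(=O)OC(C)(C)O1 | starting material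
2 | 2,2-dimethyl-6-(2-oxopropyl)-4H-1,3-dioxin-4-one | CC(=O)CC1=CC(=O)OC(C)(C)O1 | intermediate
3 | 6-(2,4-dioxopentyl)-2,2-dimethyl-4H-1,3-dioxin-4-one | CC(=O)CC(=O)CC1=CC(=O)OC(C)(C)O1 | intermediate
4 | orsellinic acid (2,4-dihydroxy-6-methylbenzoic acid) | Cc1cc(O)cc(O)c1C(=O)O | starting material
5 | benzyl 2,4-dihydroxy-6-methylbenzoate | Cc1cc(O)cc(O)c1C(=O)OCc2ccccc2 | intermediate
6 | oct-1-ene-1,3,5,7-tetrone (acylketene, not isolated) | CC(=O)CC(=O)CC(=O)C=C=O | intermediate
7 | 4-(benzyloxycarbonyl)-3-hydroxy-5-methylphenyl 3,5,7-trioxooctanoate (not isolated) | CC(=O)CC(=O)CC(=O)CC(=O)Oc1cc(C)c(C(=O)OCc2ccccc2)c(O)c1 | intermediate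
8 | 4-(benzyloxycarbonyl)-3-hydroxy-5-methylphenyl 2-hydroxy-2-methyl-4,6-dioxocyclohexane-1-carboxylate (cyclic aldol, racemic, relative configuration undefined, not isolated) | CC1(O)CC(=O)CC(=O)C1C(=O)Oc2cc(C)c(C(=O)OCc3ccccc3)c(O)c2 | intermediate
9 | benzyl 4-[(2,4-dihydroxy-6-methylbenzoyl)oxy]-2-hydroxy-6-methylbenzoate | Cc1cc(O)cc(O)c1C(=O)Oc2cc(C)c(C(=O)OCc3ccccc3)c(O)c2 | intermediate
10 | 1-(2,2-dimethyl-4-oxo-4H-1,3-dioxin-6-yl)-2,4-dioxopentan-3-yl acetate (racemic) | CC(=O)OC(C(C)=O)C(=O)CC1=CC(=O)OC(C)(C)O1 | intermediate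
11 | 2,4,6,8-tetraoxooct-7-en-3-yl acetate (acetoxy acylketene, racemic, not isolated) | CC(=O)OC(C(C)=O)C(=O)CC(=O)C=C=O | intermediate
12 | ring B O4 ester of 9 with 6-acetoxy-3,5,7-trioxooctanoic acid (racemic, not isolated) | CC(=O)OC(C(C)=O)C(=O)CC(=O)CC(=O)Oc1cc(C)c(C(=O)Oc2cc(C)c(C(=O)OCc3ccccc3)c(O)c2)c(O)c1 | intermediate
13 | ring B O4 ester of 9 with 3-acetoxy-2-hydroxy-2-methyl-4,6-dioxocyclohexane-1-carboxylic acid (cyclic aldol, racemic, relative configuration undefined, not isolated) | CC(=O)OC1C(=O)CC(=O)C(C(=O)Oc2cc(C)c(C(=O)Oc3cc(C)c(C(=O)OCc4ccccc4)c(O)c3)c(O)c2)C1(C)O | intermediate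
14 | benzyl 4-{[4-{[5-acetoxy-2,4-dihydroxy-6-methylbenzoyl]oxy}-2-hydroxy-6-methylbenzoyl]oxy}-2-hydroxy-6-methylbenzoate | CC(=O)Oc1c(O)cc(O)c(C(=O)Oc2cc(C)c(C(=O)Oc3cc(C)c(C(=O)OCc4ccccc4)c(O)c3)c(O)c2)c1C | intermediate
15 | CNP0154030.0 | CC(=O)Oc1c(O)cc(O)c(C(=O)Oc2cc(C)c(C(=O)Oc3cc(C)c(C(=O)O)c(O)c3)c(O)c2)c1C | target

Total step count: 7. Longest linear sequence: 5 steps (steps 1, 2, 4, 6, 7); step 3 is a one-step branch from 4 and step 5 branches from 3.

Steps most likely to fail:

Step 6. Capture of acylketene 11 by the electron-poor O4 phenol may be outrun by lactonisation of the ketene onto its own enol. During the amine-induced closure the chain may cyclise in the Claisen sense with expulsion of the phenol, or the acetate may shift or be cleaved. The fallback would close ring A first and form the depside bond afterwards. Setting out from 10, amine-induced aldol aromatisation of the dioxinone itself (Et3N, CH2Cl2) would give 7-hydroxy-2,2,5-trimethyl-4-oxo-4H-benzo[d][1,3]dioxin-6-yl acetate F1. Silylation (TBSCl, imidazole, DMF) would give 7-(tert-butyldimethylsilyloxy)-2,2,5-trimethyl-4-oxo-4H-benzo[d][1,3]dioxin-6-yl acetate F2. Irradiation of F2 at 300 nm in CH2Cl2 in the presence of 9 would release a quinone ketene, which ring B O4–H should capture to give the ring A O4-silylated tridepside benzyl ester F3. HF·pyridine would then return to 14.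

Step 5. The oxidant may not distinguish the two active methylene groups of 3, may acetoxylate twice, or may attack the dioxinone enol ether. The fallback would bring the oxygen in with the chain. Setting out from 1, γ-acylation of its lithium dienolate (LiN(SiMe3)2, THF, −78 °C) with (tert-butyldimethylsilyloxy)acetyl chloride would give 6-[3-(tert-butyldimethylsilyloxy)-2-oxopropyl]-2,2-dimethyl-4H-1,3-dioxin-4-one F4. Acetylation of its dianion (LiN(iPr)2, then N-methoxy-N-methylacetamide, as in step 2) would give 6-[3-(tert-butyldimethylsilyloxy)-2,4-dioxopentyl]-2,2-dimethyl-4H-1,3-dioxin-4-one F5. HF·pyridine would free 6-(3-hydroxy-2,4-dioxopentyl)-2,2-dimethyl-4H-1,3-dioxin-4-one F6, and Ac2O–pyridine would return to 10.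

Step 4. Capture of acylketene 6 may be slow or may also take place on the chelated O2 hydroxyl, the product may take up a second ketene, and the aryl triketo ester may lose the phenol again under base. The fallback would set out from 3 and 5. Aromatisation of 3 alone (Et3N, CH2Cl2) would give 7-hydroxy-2,2,5-trimethyl-4H-benzo[d][1,3]dioxin-4-one F7, and silylation (TBSCl, imidazole) would give 7-(tert-butyldimethylsilyloxy)-2,2,5-trimethyl-4H-benzo[d][1,3]dioxin-4-one F8. Photochemical acylation of 5 with F8 (300 nm, CH2Cl2) would give benzyl 4-{[4-(tert-butyldimethylsilyloxy)-2-hydroxy-6-methylbenzoyl]oxy}-2-hydroxy-6-methylbenzoate F9, and HF·pyridine would return to 9.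

**Further compounds**
F1 | step 6 | 7-hydroxy-2,2,5-trimethyl-4-oxo-4H-benzo[d][1,3]dioxin-6-yl acetate | CC(=O)Oc1c(O)cc2OC(C)(C)OC(=O)c2c1C
F2 | step 6 | 7-(tert-butyldimethylsilyloxy)-2,2,5-trimethyl-4-oxo-4H-benzo[d][1,3]dioxin-6-yl acetate | CC(=O)Oc1c(O[Si](C)(C)C(C)(C)C)cc2OC(C)(C)OC(=O)c2c1C
F3 | step 6 | benzyl 4-{[4-{[5-acetoxy-4-(tert-butyldimethylsilyloxy)-2-hydroxy-6-methylbenzoyl]oxy}-2-hydroxy-6-methylbenzoyl]oxy}-2-hydroxy-6-methylbenzoate | CC(=O)Oc1c(O[Si](C)(C)C(C)(C)C)cc(O)c(C(=O)Oc2cc(C)c(C(=O)Oc3cc(C)c(C(=O)OCc4ccccc4)c(O)c3)c(O)c2)c1C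
F4 | step 5 | 6-[3-(tert-butyldimethylsilyloxy)-2-oxopropyl]-2,2-dimethyl-4H-1,3-dioxin-4-one | CC(C)(C)[Si](C)(C)OCC(=O)CC1=CC(=O)OC(C)(C)O1
F5 | step 5 | 6-[3-(tert-butyldimethylsilyloxy)-2,4-dioxopentyl]-2,2-dimethyl-4H-1,3-dioxin-4-one (racemic) | CC(=O)C(O[Si](C)(C)C(C)(C)C)C(=O)CC1=CC(=O)OC(C)(C)O1
F6 | step 5 | 6-(3-hydroxy-2,4-dioxopentyl)-2,2-dimethyl-4H-1,3-dioxin-4-one (racemic) | CC(=O)C(O)C(=O)CC1=CC(=O)OC(C)(C)O1
F7 | step 4 | 7-hydroxy-2,2,5-trimethyl-4H-benzo[d][1,3]dioxin-4-one | Cc1cc(O)cc2OC(C)(C)OC(=O)c12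
F8 | step 4 | 7-(tert-butyldimethylsilyloxy)-2,2,5-trimethyl-4H-benzo[d][1,3]dioxin-4-one | Cc1cc(O[Si](C)(C)C(C)(C)C)cc2OC(C)(C)OC(=O)c12
F9 | step 4 | benzyl 4-{[4-(tert-butyldimethylsilyloxy)-2-hydroxy-6-methylbenzoyl]oxy}-2-hydroxy-6-methylbenzoate | Cc1cc(O[Si](C)(C)C(C)(C)C)cc(O)c1C(=O)Oc2cc(C)c(C(=O)OCc3ccccc3)c(O)c2
A1 | direct plan | benzyl 2-(benzyloxy)-4-{[2-(benzyloxy)-4-hydroxy-6-methylbenzoyl]oxy}-6-methylbenzoate | Cc1cc(O)cc(OCc2ccccc2)c1C(=O)Oc1cc(C)c(C(=O)OCc2ccccc2)c(OCc2ccccc2)c1
A2 | direct plan | 4-(benzyloxy)-6-methyl-2-oxo-2H-pyran-5-carboxylate ester of ring B O4 of A1 | CC1=C(C(=O)Oc2cc(C)c(C(=O)Oc3cc(C)c(C(=O)OCc4ccccc4)c(OCc4ccccc4)c3)c(OCc3ccccc3)c2)C(OCc2ccccc2)=CC(=O)O1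
A3 | direct plan | 2-(tert-butyldimethylsilyloxy)-1,1-bis(trimethylsilyloxy)ethene | CC(C)(C)[Si](C)(C)OC=C(O[Si](C)(C)C)O[Si](C)(C)C
A4 | direct plan | protected tridepside with ring A 2-(benzyloxy)-5-(tert-butyldimethylsilyloxy)-4-hydroxy-6-methylbenzoyl | Cc1c(O[Si](C)(C)C(C)(C)C)c(O)cc(OCc2ccccc2)c1C(=O)Oc1cc(C)c(C(=O)Oc2cc(C)c(C(=O)OCc3ccccc3)c(OCc3ccccc3)c2)c(OCc2ccccc2)c1
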